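The side chain is disconnected at C-a, the CH of pyran ring A that is bonded to C-3A of quinolone A. The C-a–CH2 bond is made in the penultimate step by Hosomi–Sakurai methallylation of the cation formed from the cis-fused pentacyclic C-a alcohol 18. Two features are exploited. O-4A donates through C-3A=C-4A, so C-a ionises to an O-alkylated quinone-methide-type cation. In the cis-fused pyran A/pyran B bicycle, the CMe2 group on fusion carbon C-b and quinolone B on the O–CH fusion carbon C-c cover one face, so the allylsilane enters trans to CMe2. One operation thus adds the four side-chain carbons and the last stereocentre; hydrogenation finishes the isobutyl group.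

Key step: step 9

Labels: quinolone A and quinolone B are the two 7,8-dimethoxy-1-methylquinolin-2-one units. Pyran A is O-4A, C-4A, C-3A, C-a, C-b, C-c. Pyran B is O-4B, C-4B, C-3B, C-c, C-b, CMe2. Configurations are written (a,b,c) for C-a, C-b, C-c. The target is (aS,bS,cR); alcohol 18 is (aR,bS,cR), with OH cis to CMe2.

Assumption: the facial preference of the cinchona thiourea in step 7 cannot be predicted with confidence for this substrate. The pseudoenantiomer that delivers the (bS,cR) ketone is identified in a first run, and the route is written for it.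

Step 1
Reactants: 1 2,3-dimethoxyaniline
Product: 3 2,3-dimethoxy-N-methylaniline, via hemiaminal ether 2 (not isolated)
Conditions: (CH2O)n, NaOMe, MeOH, reflux; then NaBH4, reflux
Reagents that add atoms: paraformaldehyde (as formaldehyde) C=O
Why: Reductive mono-N-methylation: under methoxide the aniline and formaldehyde should give the N-(methoxymethyl)aniline 2, which NaBH4 reduces to the N-methyl compound, and a second methyl group cannot enter because the secondary amine appears only in the reduction stage.

Step 2
Reactants: 3 2,3-dimethoxy-N-methylaniline; 4 diethyl malonate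
Product: 6 4-hydroxy-7,8-dimethoxy-1-methylquinolin-2(1H)-one, via malonamate ester 5 (not isolated)
Conditions: Ph2O, 250 °C, EtOH distilled off
Reagents that add atoms: none
Why: Thermal aminolysis of one ester group gives anilide ester 5, which should lose ethanol and acylate the only free ortho position (para to the 3-methoxy group) in a Friedel–Crafts-type ring closure, the standard condensation route to 4-hydroxy-1-alkylquinolin-2-ones.

Step 3
Reactants: 6 4-hydroxy-7,8-dimethoxy-1-methylquinolin-2(1H)-one
Product: 8 4-hydroxy-7,8-dimethoxy-1-methyl-2-oxo-1,2-dihydroquinoline-3-carbaldehyde, via enaminone 7 (not isolated)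
Conditions: Me2NCH(OMe)2, toluene, 80 °C; then aq. NaOH, EtOH, 50 °C; HCl
Reagents that add atoms: N,N-dimethylformamide dimethyl acetal COC(OC)N(C)C; water O
Why: C-3 of the 4-hydroxyquinolone is a 1,3-dicarbonyl-type carbon that condenses with the amide acetal to enaminone 7, and hydroxide should then replace dimethylamine by addition–elimination to unmask the formyl group (formylation through an aminomethylene derivative).

Step 4
Reactants: 8 4-hydroxy-7,8-dimethoxy-1-methyl-2-oxo-1,2-dihydroquinoline-3-carbaldehyde; 9 prenal (3-methylbut-2-enal)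
Product: 12 7,8-dimethoxy-2,2,6-trimethyl-5-oxo-5,6-dihydro-2H-pyrano[3,2-c]quinoline-3-carbaldehyde, via oxa-Michael adduct 10 (not isolated), via aldol adduct 11 (not isolated)
Conditions: K2CO3, 1,4-dioxane, reflux
Reagents that add atoms: none
Why: Domino oxa-Michael/aldol condensation of the kind used for salicylaldehydes and enals: the quinolone 4-oxide should add to C-3 of prenal, the tethered aldehyde then closes onto the ring formyl group, and irreversible loss of water gives the 2H-pyran-3-carbaldehyde (pyran B with C-b=C-c).

Step 5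
Reactants: 12 7,8-dimethoxy-2,2,6-trimethyl-5-oxo-5,6-dihydro-2H-pyrano[3,2-c]quinoline-3-carbaldehyde
Product: 13 7,8-dimethoxy-2,2,6-trimethyl-5-oxo-5,6-dihydro-2H-pyrano[3,2-c]quinoline-3-carboxylic acid
Conditions: NaClO2, NaH2PO4, 2-methyl-2-butene, t-BuOH/H2O, rt
Reagents that add atoms: sodium chlorite [Na+].[O-]Cl=O
Why: Pinnick oxidation should convert the conjugated aldehyde into the acid without touching the alkene, the vinylogous ester or the dimethoxyarene, because the hypochlorite formed is trapped by 2-methyl-2-butene.

Step 6
Reactants: 13 7,8-dimethoxy-2,2,6-trimethyl-5-oxo-5,6-dihydro-2H-pyrano[3,2-c]quinoline-3-carboxylic acid; 6 4-hydroxy-7,8-dimethoxy-1-methylquinolin-2(1H)-one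
Product: 15 4-hydroxy-7,8-dimethoxy-3-[(7,8-dimethoxy-2,2,6-trimethyl-5-oxo-5,6-dihydro-2H-pyrano[3,2-c]quinolin-3-yl)carbonyl]-1-methylquinolin-2(1H)-one, via enol ester 14 (not isolated)
Conditions: DCC, DMAP, CH2Cl2, 0 → 40 °C
Reagents that add atoms: none
Why: Steglich O-acylation of the 4-hydroxy group followed by DMAP-mediated O-to-C acyl migration (Fries-type, through an acylpyridinium/quinolonate ion pair) should give the 3-acyl-4-hydroxyquinolone, which is held as a hydrogen-bonded chelate, as is usual for 4-hydroxycoumarins and 4-hydroxyquinolones.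

Step 7
Reactants: 15 open-chain 3-acyl-4-hydroxyquinolone (enone C-a(=O)–C-b=C-c)
Product: 17 cis-fused pentacyclic C-a ketone (bS,cR), via enol 16 (not isolated)
Conditions: 9-amino(9-deoxy)-epi-quinidine or -epi-quinine N-[3,5-bis(trifluoromethyl)phenyl]thiourea (10 mol%; the pseudoenantiomer that gives 17), toluene/CH2Cl2, −20 °C
Reagents that add atoms: none
Why: Bifunctional amine–thiourea-catalysed intramolecular oxa-Michael addition (6-endo-trig), the ring closure known for flavanones and for cis-fused chromeno-chromanones: the thiourea binds the chelating acyl group while the amine delivers the quinolone O-4A to one face of C-c, which sets C-c (R), and ketonisation of enol 16 by protonation at C-b on the face giving the less strained cis ring fusion sets C-b (S).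

Step 8
Reactants: 17 cis-fused pentacyclic C-a ketone (bS,cR)
Product: 18 cis-fused pentacyclic C-a alcohol (aR,bS,cR)
Conditions: NaBH4, CeCl3·7H2O, MeOH/CH2Cl2, −40 °C
Reagents that add atoms: none
Why: Luche 1,2-reduction, run directly after step 7, should outpace both hydride addition at C-4A and base-mediated ring opening, with hydride entering from the convex face to place the hydroxyl cis to CMe2; this C-a configuration is erased in step 9.

Step 9
Reactants: 18 cis-fused pentacyclic C-a alcohol (aR,bS,cR); 19 methallyltrimethylsilane
Product: 20 C-a (2-methylallyl) pentacycle (aS,bS,cR)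
Conditions: BF3·OEt2 (promoter, excess), 19 (4 equiv), CH2Cl2, −78 → −20 °C
Reagents that add atoms: none
Why: BF3 activates the C-a hydroxyl and ionises it to a cation delocalised through C-3A=C-4A onto O-4A; the alkene of the silane attacks C-a, and the resulting β-silyl cation loses silicon to the departed hydroxide, leaving the 2-methylallyl group on C-a. The closest known reaction is the Hosomi–Sakurai allylation of chroman-4-yl, xanthenyl and related benzylic cations generated directly from the alcohols with a Lewis acid. No ring is closed. The new stereocentre C-a (S) is set by the substrate: in the cis-fused bicycle the CMe2 group on C-b and quinolone B on C-c lie over one face of the planar cation, so the silane approaches from the convex face and the side chain ends up trans to CMe2, whatever the configuration of the alcohol. The step needs ionisation at C-a in preference to the C-c–O-4A bond, and capture in preference to loss of the C-b proton; the first is secured because the free hydroxyl is the group BF3 activates at low temperature whereas C-c carries only a weakly basic vinylogous ester oxygen, the second by the excess of the reactive 2-substituted allylsilane.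

Step 10
Reactants: 20 C-a (2-methylallyl) pentacycle (aS,bS,cR)
Product: 21 target CNP0275598.1 (aS,bS,cR)
Conditions: H2 (1 atm), Pd/C, EtOAc, rt
Reagents that add atoms: none
Why: Heterogeneous hydrogenation of the unhindered 1,1-disubstituted alkene should be far faster than reduction of the quinolone rings or hydrogenolysis of the pyran C–O bonds, creates no stereocentre, and would give the same isobutyl group even if the double bond migrated first.

Compound list
1 | 2,3-dimethoxyaniline | COc1cccc(N)c1OC | starting material
2 | N-(methoxymethyl)-2,3-dimethoxyaniline | COCNc1cccc(OC)c1OC | intermediate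
3 | 2,3-dimethoxy-N-methylaniline | CNc1cccc(OC)c1OC | intermediate
4 | diethyl malonate | CCOC(=O)CC(=O)OCC | starting material
5 | ethyl 3-[(2,3-dimethoxyphenyl)(methyl)amino]-3-oxopropanoate | CCOC(=O)CC(=O)N(C)c1cccc(OC)c1OC | intermediate
6 | 4-hydroxy-7,8-dimethoxy-1-methylquinolin-2(1H)-one | COc1ccc2c(O)cc(=O)n(C)c2c1OC | intermediate
7 | 3-[(dimethylamino)methylidene]-7,8-dimethoxy-1-methylquinoline-2,4(1H,3H)-dione | CN(C)C=C1C(=O)c2ccc(OC)c(OC)c2N(C)C1=O | intermediate
8 | 4-hydroxy-7,8-dimethoxy-1-methyl-2-oxo-1,2-dihydroquinoline-3-carbaldehyde | COc1ccc2c(O)c(C=O)c(=O)n(C)c2c1OC | intermediate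
9 | prenal (3-methylbut-2-enal) | CC(C)=CC=O | starting material
10 | 7,8-dimethoxy-1-methyl-4-[(2-methyl-4-oxobutan-2-yl)oxy]-2-oxo-1,2-dihydroquinoline-3-carbaldehyde | COc1ccc2c(OC(C)(C)CC=O)c(C=O)c(=O)n(C)c2c1OC | intermediate
11 | 4-hydroxy-7,8-dimethoxy-2,2,6-trimethyl-5-oxo-3,4,5,6-tetrahydro-2H-pyrano[3,2-c]quinoline-3-carbaldehyde (racemic, diastereomer mixture) | O=CC1C(O)c2c(c3ccc(OC)c(OC)c3n(C)c2=O)OC1(C)C | intermediate
12 | 7,8-dimethoxy-2,2,6-trimethyl-5-oxo-5,6-dihydro-2H-pyrano[3,2-c]quinoline-3-carbaldehyde | O=CC1=Cc2c(c3ccc(OC)c(OC)c3n(C)c2=O)OC1(C)C | intermediate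
13 | 7,8-dimethoxy-2,2,6-trimethyl-5-oxo-5,6-dihydro-2H-pyrano[3,2-c]quinoline-3-carboxylic acid | OC(=O)C1=Cc2c(c3ccc(OC)c(OC)c3n(C)c2=O)OC1(C)C | intermediate
14 | 7,8-dimethoxy-1-methyl-2-oxo-1,2-dihydroquinolin-4-yl ester of acid 13 | COc1ccc2c(OC(=O)C3=Cc4c(c5ccc(OC)c(OC)c5n(C)c4=O)OC3(C)C)cc(=O)n(C)c2c1OC | intermediate
15 | 4-hydroxy-7,8-dimethoxy-3-[(7,8-dimethoxy-2,2,6-trimethyl-5-oxo-5,6-dihydro-2H-pyrano[3,2-c]quinolin-3-yl)carbonyl]-1-methylquinolin-2(1H)-one | COc1ccc2c(O)c(C(=O)C3=Cc4c(c5ccc(OC)c(OC)c5n(C)c4=O)OC3(C)C)c(=O)n(C)c2c1OC | intermediate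
16 | enol form of ketone 17 (C-a(OH)=C-b; C-c configured as in 17) | COc1ccc2c3c(c(=O)n(C)c2c1OC)C(O)=C1[C@@H](O3)c2c(c3ccc(OC)c(OC)c3n(C)c2=O)OC1(C)C | intermediate
17 | cis-fused pentacyclic C-a ketone (bS,cR); H on C-b and C-c on the same face | COc1ccc2c3c(c(=O)n(C)c2c1OC)C(=O)[C@H]1[C@@H](O3)c2c(c3ccc(OC)c(OC)c3n(C)c2=O)OC1(C)C | intermediate
18 | cis-fused pentacyclic C-a alcohol (aR,bS,cR); OH cis to CMe2 | COc1ccc2c3c(c(=O)n(C)c2c1OC)[C@H](O)[C@H]1[C@@H](O3)c2c(c3ccc(OC)c(OC)c3n(C)c2=O)OC1(C)C | intermediate
19 | methallyltrimethylsilane | CC(=C)C[Si](C)(C)C | starting material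
20 | C-a (2-methylallyl) pentacycle (aS,bS,cR); side chain trans to CMe2 | COc1ccc2c3c(c(=O)n(C)c2c1OC)[C@@H](CC(C)=C)[C@H]1[C@@H](O3)c2c(c3ccc(OC)c(OC)c3n(C)c2=O)OC1(C)C | intermediate
21 | CNP0275598.1 (aS,bS,cR); isobutyl trans to CMe2, cis ring fusion | COc1ccc2c3c(c(=O)n(C)c2c1OC)[C@@H](CC(C)C)[C@H]1[C@@H](O3)c2c(c3ccc(OC)c(OC)c3n(C)c2=O)OC1(C)C | target

Total steps: 10. Longest linear sequence: 10 steps (1 to 21); compound 6 is made once and enters twice, in steps 3 and 6.

Steps most likely to fail

Step 9. BF3 held by the two lactam carbonyls may slow ionisation at C-a, so that loss of the C-b proton, cleavage of the C-c–O-4A bond or protodesilylation of the silane overtakes C–C bond formation. The fallback makes the same bond through a radical instead of a cation. It sets out from 18: acylation with PhOC(S)Cl (pyridine, DMAP, CH2Cl2) should give the O-phenyl thionocarbonate of 18 F1. Heating F1 with tributyl(2-methylallyl)stannane and AIBN in benzene at 80 °C (Keck radical allylation) should generate the C-a radical, which is trapped on the same convex face. The route is rejoined at 20.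

Step 7. The amine of the catalyst may also mediate reversible ring opening (retro-oxa-Michael), eroding enantiomeric purity, or closure may stay incomplete if the chelated open form is favoured. The fallback moves the enantioselection to the reduction. It sets out from 15: Et3N in CH2Cl2 should close the ring without selectivity, giving 17 together with the enantiomer of 17 F2. Asymmetric transfer hydrogenation of this racemate with RuCl(TsDPEN)(p-cymene) in HCO2H/Et3N is run as a dynamic kinetic resolution. The slow-reacting enantiomer racemises by base-mediated ring opening and reclosure, the known behaviour of 2,3-disubstituted chroman-4-ones, while the matched one is reduced. The catalyst enantiomer is chosen to reduce 17. The route is rejoined at 18, with step 8 no longer needed.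

Step 4. The delocalised quinolone oxygen of 8 may add too slowly and reversibly to the fully substituted β-carbon of prenal, so that base-mediated self-condensation of the enal consumes it first. The fallback closes pyran B first by a well-established annulation and attaches the carboxyl carbon afterwards. It sets out from 6 and 9: heating in pyridine (Knoevenagel condensation/oxa-6π-electrocyclisation) should give 7,8-dimethoxy-2,2,6-trimethyl-2H-pyrano[3,2-c]quinolin-5(6H)-one F3. NBS in DMSO/H2O should give the trans bromohydrin F4, with Br on C-b and OH on C-c. Dehydration with TsOH in refluxing toluene should give the 3-bromo-2H-pyran F5. Hydroxycarbonylation (Pd(OAc)2, Xantphos, CO, K2CO3, dioxane/H2O, 80 °C) rejoins the route at 13, so 8 and 12 are bypassed.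

Further compounds
F1 | step 9 | O-phenyl thionocarbonate of alcohol 18 (aR,bR,cR) | COc1ccc2c3c(c(=O)n(C)c2c1OC)[C@H](OC(=S)Oc4ccccc4)[C@H]1[C@@H](O3)c2c(c3ccc(OC)c(OC)c3n(C)c2=O)OC1(C)C
F2 | step 7 | enantiomer of ketone 17 (bR,cS), formed with 17 as the racemate | COc1ccc2c3c(c(=O)n(C)c2c1OC)C(=O)[C@@H]1[C@H](O3)c2c(c3ccc(OC)c(OC)c3n(C)c2=O)OC1(C)C
F3 | step 4 | 7,8-dimethoxy-2,2,6-trimethyl-2H-pyrano[3,2-c]quinolin-5(6H)-one | C1=Cc2c(c3ccc(OC)c(OC)c3n(C)c2=O)OC1(C)C
F4 | step 4 | trans-3-bromo-4-hydroxy-7,8-dimethoxy-2,2,6-trimethyl-3,4-dihydro-2H-pyrano[3,2-c]quinolin-5(6H)-one (racemic; one enantiomer drawn) | Br[C@@H]1[C@@H](O)c2c(c3ccc(OC)c(OC)c3n(C)c2=O)OC1(C)C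
F5 | step 4 | 3-bromo-7,8-dimethoxy-2,2,6-trimethyl-2H-pyrano[3,2-c]quinolin-5(6H)-one | BrC1=Cc2c(c3ccc(OC)c(OC)c3n(C)c2=O)OC1(C)C
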